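**Retrosynthetic overview**

- Target ⇐ desilylation ⇐ dehydration at one end (C5–OH → C4=C5) of a C2-symmetric bis(tertiary allylic alcohol) in which both end rings are the diol-type ring B.
- That diol ⇐ one operation: two acyclic alkynones plus one C20 bis(alkenylboronate) under zerovalent palladium. Each end closes C5–C6 (six-membered ring), joins C7–C8, and fixes the 6E exocyclic alkene and the C5 carbinol.
- Alkynone ⇐ 2,2-dimethylpent-4-enal (alkyne homologation, ozonolysis, Keck methallylation to set C3, silylation, ozonolysis).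
- Bis-boronate ⇐ polyene diiodide ⇐ Wittig reaction of a C12 bis-phosphonium salt (from oxidative dimerisation of the stannane of (E)-3-methylpent-2-en-4-yn-1-ol) with (E)-3-iodo-2-methylacrolein.
- Ring order: both rings form together in the palladium step; ring A is afterwards converted to its cyclohexene form.

Assumption: locants follow carotenoid numbering for each half (ring C1–C6, ring methyl on C5, chain C7–C15); ring A is the cyclohexenol end (unprimed), ring B the diol end (primed); the target is read as (3S,3'S,5'R,6E,6'E) with an all-E chain; the methallylstannane, the C6 enynol and the iodo-alcohol are bought.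

**Route**

Step 1
Reactants: 1 2,2-dimethylpent-4-enal
Product: 2 3,3-dimethylhex-5-en-1-yne
Conditions: dimethyl (1-diazo-2-oxopropyl)phosphonate, K2CO3, MeOH, 0 °C to rt
Reagents that add atoms: dimethyl (1-diazo-2-oxopropyl)phosphonate, CC(=O)C(=[N+]=[N-])P(=O)(OC)OC
Why: Seyferth–Gilbert homologation in the Ohira–Bestmann version converts the non-enolisable neopentyl aldehyde into the terminal alkyne (the future C6≡C7) without touching the alkene.

Step 2
Reactants: 2 3,3-dimethylhex-5-en-1-yne
Product: 4 3,3-dimethylpent-4-ynal, via ozonide 3 (not isolated)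
Conditions: O3, CH2Cl2, −78 °C (indicator end point); then Me2S, −78 °C to rt
Reagents that add atoms: ozone, [O-][O+]=O
Why: Chemoselective ozonolysis with reductive work-up (alkenes react far faster with ozone than terminal alkynes) cuts the vinyl group to the aldehyde that becomes C3.

Step 3
Reactants: 4 3,3-dimethylpent-4-ynal; 5 tributyl(2-methylprop-2-en-1-yl)stannane
Product: 7 (4R)-2,6,6-trimethyloct-1-en-7-yn-4-ol, via stannyl ether 6 (not isolated)
Conditions: (R)-BINOL (20 mol%), Ti(OiPr)4 (10 mol%), 4 Å MS, CH2Cl2, −20 °C; aq. NaHCO3 work-up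
Reagents that add atoms: none
Why: Keck asymmetric methallylation: the (R)-BINOL/Ti(OiPr)4 Lewis acid exposes the Re face of the aldehyde to the methallylstannane and sets the carbinol centre as (4R), which is the future C3/C3' (3S in the rings; the descriptor changes only because CIP priorities change).

Step 4
Reactants: 7 (4R)-2,6,6-trimethyloct-1-en-7-yn-4-ol
Product: 8 tert-butyldimethyl{[(4R)-2,6,6-trimethyloct-1-en-7-yn-4-yl]oxy}silane
Conditions: TBSCl, imidazole, DMF, rt
Reagents that add atoms: tert-butyldimethylsilyl chloride, CC(C)(C)[Si](C)(C)Cl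
Why: Standard silylation of the secondary alcohol; the terminal alkyne C–H is not silylated under imidazole.

Step 5
Reactants: 8 tert-butyldimethyl{[(4R)-2,6,6-trimethyloct-1-en-7-yn-4-yl]oxy}silane
Product: 10 (4S)-4-[(tert-butyldimethylsilyl)oxy]-6,6-dimethyloct-7-yn-2-one, via ozonide 9 (not isolated)
Conditions: O3, CH2Cl2, −78 °C (indicator end point); then Me2S, −78 °C to rt
Reagents that add atoms: ozone, [O-][O+]=O
Why: Ozonolysis of the 1,1-disubstituted alkene (again much faster than the alkyne) unmasks the methyl ketone C5(=O)–CH3 with the silyl ether intact and no change at the stereocentre.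

Step 6
Reactants: 11 (2E)-3-methylpent-2-en-4-yn-1-ol
Product: 12 (2E,4E)-3-methyl-5-(tributylstannyl)penta-2,4-dien-1-ol
Conditions: Bu3SnH, PdCl2(PPh3)2 (2 mol%), THF, 0 °C
Reagents that add atoms: tributyltin hydride, CCCC[SnH](CCCC)CCCC
Why: Palladium-catalysed syn-hydrostannation of the terminal alkyne of the conjugated enyne places tin on the terminal carbon and gives the 4E alkene, leaving the 2E alkene untouched.

Step 7
Reactants: 12 (2E,4E)-3-methyl-5-(tributylstannyl)penta-2,4-dien-1-ol (2 equiv)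
Product: 13 (2E,4E,6E,8E)-3,8-dimethyldeca-2,4,6,8-tetraene-1,10-diol
Conditions: CuCl2 (1.1 equiv per tin), DMF, 0 °C to rt, dark
Reagents that add atoms: none
Why: Copper-mediated oxidative homocoupling of the alkenylstannane (tin-to-copper transmetalation and dimerisation with retention of alkene geometry) forms the C15–C15' bond and the all-E tetraene diol.

Step 8
Reactants: 13 (2E,4E,6E,8E)-3,8-dimethyldeca-2,4,6,8-tetraene-1,10-diol
Product: 14 [(2E,4E,6E,8E)-3,8-dimethyldeca-2,4,6,8-tetraene-1,10-diyl]bis(triphenylphosphonium) dibromide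
Conditions: PPh3·HBr (2.1 equiv), MeOH, rt
Reagents that add atoms: triphenylphosphonium bromide, [Br-].c1ccc(cc1)[PH+](c1ccccc1)c1ccccc1
Why: Polyene-conjugated primary allylic alcohols are converted by PPh3·HBr into the primary allylic phosphonium salts (SN1-type substitution, the standard carotenoid Wittig-salt formation), the fully conjugated primary salt being the thermodynamic product.

Step 9
Reactants: 15 (2E)-3-iodo-2-methylprop-2-en-1-ol
Product: 16 (2E)-3-iodo-2-methylprop-2-enal
Conditions: MnO2, CH2Cl2, rt, dark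
Reagents that add atoms: none
Why: MnO2 oxidises the allylic alcohol to the enal without isomerising the vinyl iodide.

Step 10
Reactants: 14 [(2E,4E,6E,8E)-3,8-dimethyldeca-2,4,6,8-tetraene-1,10-diyl]bis(triphenylphosphonium) dibromide; 16 (2E)-3-iodo-2-methylprop-2-enal (2.2 equiv)
Product: 19 (1E,3E,5E,7E,9E,11E,13E,15E)-1,16-diiodo-2,6,11,15-tetramethylhexadeca-1,3,5,7,9,11,13,15-octaene, via bis-ylide 17 (not isolated), via mono-olefinated ylide 18 (not isolated)
Conditions: NaOMe (2.2 equiv), MeOH–CH2Cl2, −20 °C, then 16, to rt; then heptane, 80 °C, dark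
Reagents that add atoms: none
Why: Two-fold Wittig olefination of the polyenyl bis-ylide at its α-carbons builds C10=C11 and C10'=C11'; the new disubstituted alkenes form as E/Z mixtures that equilibrate thermally to all-E as is usual for carotenoid polyenes, while the trisubstituted vinyl iodides keep their E geometry.

Step 11
Reactants: 19 (1E,3E,5E,7E,9E,11E,13E,15E)-1,16-diiodo-2,6,11,15-tetramethylhexadeca-1,3,5,7,9,11,13,15-octaene
Product: 21 2,2'-[(1E,3E,5E,7E,9E,11E,13E,15E)-2,6,11,15-tetramethylhexadeca-1,3,5,7,9,11,13,15-octaene-1,16-diyl]bis(4,4,5,5-tetramethyl-1,3,2-dioxaborolane), via iodo boronate 20 (not isolated)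
Conditions: B2pin2 (2.4 equiv), PdCl2(PPh3)2 (5 mol%), PPh3, KOPh, toluene, 50 °C, dark
Reagents that add atoms: bis(pinacolato)diboron, CC1(C)OB(OC1(C)C)B1OC(C)(C)C(C)(C)O1
Why: Miyaura borylation (oxidative addition of zerovalent palladium into the C–I bonds, transmetalation with phenoxide-activated diboron, reductive elimination) replaces both iodides by Bpin with retention of geometry, and KOPh at 50 °C suppresses Suzuki self-coupling.

Step 12
Reactants: 10 (4S)-4-[(tert-butyldimethylsilyl)oxy]-6,6-dimethyloct-7-yn-2-one (2.2 equiv); 21 the bis-boronate of step 11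
Product: 23 C2-symmetric (3S,5R,6E,3'S,5'R,6'E)-bis-TBS diol = (1R,5S,1'R,5'S)-2,2'-[(2E,4E,6E,8E,10E,12E,14E,16E)-3,7,12,16-tetramethyloctadeca-2,4,6,8,10,12,14,16-octaene-1,18-diylidene]bis{5-[(tert-butyldimethylsilyl)oxy]-1,3,3-trimethylcyclohexan-1-ol}, via mono-cyclised boronate 22 (not isolated)
Conditions: Pd2(dba)3 (5 mol%), PCy3 (20 mol%), MeOH–THF (1:1), 60 °C, degassed, dark
Reagents that add atoms: none
Why: Proposed new method: a two-fold Tsukamoto-type anti-Wacker alkenylative cyclisation, in which zerovalent palladium bound to the terminal alkyne makes C6 nucleophilic, C6 attacks the tethered methyl ketone from the side of the alkyne opposite to palladium (6-exo closure helped by the gem-dimethyl group), methanol protonates the alkoxide, and the alkenylpalladium at C7 transmetalates with one B–C8 end of 21 and reductively eliminates, so that C5 and C8 end up trans across C6=C7 (6E); the new carbinol centre is set by a chair transition state with OTBS and the ketone methyl equatorial and the developing alkoxide axial (the alternative puts that methyl 1,3-diaxial to a C1 methyl), giving the (3S,5R) ring at both ends; the closest known reaction is the Pd(PPh3)4/MeOH cyclisation of alkynals and alkynones with aryl- and alkenylboronic acids, here run twice on a bis-boronate.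

Step 13
Reactants: 23 the C2-symmetric bis-TBS diol
Product: 25 bis-TBS ether of the target [(3S,6E)-ring A cyclohexene end, (3'S,5'R,6'E)-ring B carbinol end], via sulfamate 24 (not isolated)
Conditions: Burgess reagent (1.0 equiv), Et3N (cat.), toluene, 0 °C to 40 °C, dark
Reagents that add atoms: none
Why: Burgess dehydration: the tertiary, polyene-conjugated allylic sulfamate eliminates (syn-elimination with ion-pair character) towards C4 to give the more substituted ring alkene conjugated with the chain; because 23 is C2-symmetric either carbinol gives the same product, and one equivalent of reagent limits reaction to one end (statistical, about 45–50% with unreacted diol recycled and the bis-ene separated), leaving C3, C3' and C5' untouched.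

Step 14
Reactants: 25 bis-TBS ether of the target
Product: 26 target, (3S,3'S,5'R,6E,6'E)-retro-carotenoid triol (CNP0269135.2)
Conditions: TBAF, AcOH (buffer), THF, 0 °C to rt, dark
Reagents that add atoms: none
Why: Fluoride cleaves both secondary TBS ethers (silyl ether deprotection) under buffered conditions that neither ionise the tertiary allylic alcohol nor isomerise the polyene.

**Compound list**

1 | 2,2-dimethylpent-4-enal | C=CCC(C)(C)C=O | starting material
2 | 3,3-dimethylhex-5-en-1-yne | C=CCC(C)(C)C#C | intermediate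
3 | 3-(2,2-dimethylbut-3-yn-1-yl)-1,2,4-trioxolane | C#CC(C)(C)CC1OCOO1 | intermediate (not isolated)
4 | 3,3-dimethylpent-4-ynal | O=CCC(C)(C)C#C | intermediate
5 | tributyl(2-methylprop-2-en-1-yl)stannane | CC(=C)C[Sn](CCCC)(CCCC)CCCC | starting material
6 | tributyl{[(4R)-2,6,6-trimethyloct-1-en-7-yn-4-yl]oxy}stannane | CC(=C)C[C@@H](O[Sn](CCCC)(CCCC)CCCC)CC(C)(C)C#C | intermediate (not isolated)
7 | (4R)-2,6,6-trimethyloct-1-en-7-yn-4-ol | CC(=C)C[C@@H](O)CC(C)(C)C#C | intermediate
8 | tert-butyldimethyl{[(4R)-2,6,6-trimethyloct-1-en-7-yn-4-yl]oxy}silane | CC(=C)C[C@@H](O[Si](C)(C)C(C)(C)C)CC(C)(C)C#C | intermediate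
9 | 3-methyl-3-{(2S)-2-[(tert-butyldimethylsilyl)oxy]-4,4-dimethylhex-5-yn-1-yl}-1,2,4-trioxolane (epimers at the trioxolane carbon) | CC1(C[C@@H](O[Si](C)(C)C(C)(C)C)CC(C)(C)C#C)OCOO1 | intermediate (not isolated)
10 | (4S)-4-[(tert-butyldimethylsilyl)oxy]-6,6-dimethyloct-7-yn-2-one | CC(=O)C[C@@H](O[Si](C)(C)C(C)(C)C)CC(C)(C)C#C | intermediate
11 | (2E)-3-methylpent-2-en-4-yn-1-ol | C#C/C(C)=C/CO | starting material
12 | (2E,4E)-3-methyl-5-(tributylstannyl)penta-2,4-dien-1-ol | CCCC[Sn](CCCC)(CCCC)/C=C/C(C)=C/CO | intermediate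
13 | (2E,4E,6E,8E)-3,8-dimethyldeca-2,4,6,8-tetraene-1,10-diol | OC/C=C(C)/C=C/C=C/C(C)=C/CO | intermediate
14 | [(2E,4E,6E,8E)-3,8-dimethyldeca-2,4,6,8-tetraene-1,10-diyl]bis(triphenylphosphonium) dibromide | [Br-].[Br-].c1ccccc1[P+](c1ccccc1)(c1ccccc1)C/C=C(C)/C=C/C=C/C(C)=C/C[P+](c1ccccc1)(c1ccccc1)c1ccccc1 | intermediate
15 | (2E)-3-iodo-2-methylprop-2-en-1-ol | I/C=C(C)/CO | starting material
16 | (2E)-3-iodo-2-methylprop-2-enal | I/C=C(C)/C=O | intermediate
17 | bis-ylide of 14, all-E | c1ccccc1[P+](c1ccccc1)(c1ccccc1)[CH-]/C=C(C)/C=C/C=C/C(C)=C/[CH-][P+](c1ccccc1)(c1ccccc1)c1ccccc1 | intermediate (not isolated)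
18 | mono-olefinated ylide, all-E iodo-hexaenyl phosphorus ylide | c1ccccc1[P+](c1ccccc1)(c1ccccc1)[CH-]/C=C(C)/C=C/C=C/C(C)=C/C=C/C(C)=C/I | intermediate (not isolated)
19 | (1E,3E,5E,7E,9E,11E,13E,15E)-1,16-diiodo-2,6,11,15-tetramethylhexadeca-1,3,5,7,9,11,13,15-octaene | I/C=C(C)/C=C/C=C(C)/C=C/C=C/C(C)=C/C=C/C(C)=C/I | intermediate
20 | all-E 16-iodo-2,6,11,15-tetramethylhexadeca-1,3,5,7,9,11,13,15-octaen-1-yl pinacol boronate | CC1(C)OB(OC1(C)C)/C=C(C)/C=C/C=C(C)/C=C/C=C/C(C)=C/C=C/C(C)=C/I | intermediate (not isolated)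
21 | 2,2'-[(1E,3E,5E,7E,9E,11E,13E,15E)-2,6,11,15-tetramethylhexadeca-1,3,5,7,9,11,13,15-octaene-1,16-diyl]bis(4,4,5,5-tetramethyl-1,3,2-dioxaborolane) | CC1(C)OB(OC1(C)C)/C=C(C)/C=C/C=C(C)/C=C/C=C/C(C)=C/C=C/C(C)=C/B1OC(C)(C)C(C)(C)O1 | intermediate
22 | (1R,5S,2E)-5-[(tert-butyldimethylsilyl)oxy]-1,3,3-trimethyl-2-[(2E,4E,6E,8E,10E,12E,14E,16E)-3,7,12,16-tetramethyl-17-(4,4,5,5-tetramethyl-1,3,2-dioxaborolan-2-yl)heptadeca-2,4,6,8,10,12,14,16-octaen-1-ylidene]cyclohexan-1-ol | O[C@]1(C)C[C@@H](O[Si](C)(C)C(C)(C)C)CC(C)(C)\C1=C/C=C(C)/C=C/C=C(C)/C=C/C=C/C(C)=C/C=C/C(C)=C/B1OC(C)(C)C(C)(C)O1 | intermediate (not isolated)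
23 | C2-symmetric (3S,5R,6E,3'S,5'R,6'E)-bis-TBS diol, both ends ring B | O[C@]1(C)C[C@@H](O[Si](C)(C)C(C)(C)C)CC(C)(C)\C1=C/C=C(C)/C=C/C=C(C)/C=C/C=C/C(C)=C/C=C/C(C)=C/C=C1\C(C)(C)C[C@H](O[Si](C)(C)C(C)(C)C)C[C@@]1(C)O | intermediate
24 | triethylammonium salt of the mono-(N-methoxycarbonyl)sulfamate of 23 | CC[NH+](CC)CC.COC(=O)[N-]S(=O)(=O)O[C@]1(C)C[C@@H](O[Si](C)(C)C(C)(C)C)CC(C)(C)\C1=C/C=C(C)/C=C/C=C(C)/C=C/C=C/C(C)=C/C=C/C(C)=C/C=C1\C(C)(C)C[C@H](O[Si](C)(C)C(C)(C)C)C[C@@]1(C)O | intermediate (not isolated)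
25 | (3S,3'S,5'R,6E,6'E)-3,3'-bis-O-TBS ether of the target | CC1=C[C@@H](O[Si](C)(C)C(C)(C)C)CC(C)(C)\C1=C/C=C(C)/C=C/C=C(C)/C=C/C=C/C(C)=C/C=C/C(C)=C/C=C1\C(C)(C)C[C@H](O[Si](C)(C)C(C)(C)C)C[C@@]1(C)O | intermediate
26 | (1S,4E)-4-{(2E,4E,6E,8E,10E,12E,14E,16E,18E)-18-[(2R,4S)-2,4-dihydroxy-2,6,6-trimethylcyclohexylidene]-3,7,12,16-tetramethyloctadeca-2,4,6,8,10,12,14,16-octaen-1-ylidene}-3,5,5-trimethylcyclohex-2-en-1-ol | CC1=C[C@@H](O)CC(C)(C)\C1=C/C=C(C)/C=C/C=C(C)/C=C/C=C/C(C)=C/C=C/C(C)=C/C=C1\C(C)(C)C[C@H](O)C[C@@]1(C)O | target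

**Step count and risks**

Total: 14 steps. Longest linear sequence: 8 steps (1→2→4→7→8→10→23→25→26, or equally 11→12→13→14→19→21→23→25→26).

Three steps most likely to fail:

Step 12. The combination of a methyl ketone, a terminal alkyne and a polyenyl bis-boronate is untested. Specific worries are the C5 diastereoselectivity, alkyne oligomerisation, and palladium-induced ionisation of the tertiary allylic alcohols formed.

Step 13. The yield is capped by statistics. Some exocyclic methylene isomer may form, and the remaining carbinol may ionise. The fallback sets out from 10 and 21 and comes back at 25. With 21 in three-fold excess, the coupling of step 12 stops at mono-adduct 22, which is isolated and the surplus 21 recovered. Its single tertiary alcohol is dehydrated with excess Burgess reagent through the sulfamate salt F1 (not isolated) to the ring A dienyl boronate F2. A second coupling of F2 with one equivalent of 10 under the step-12 conditions closes ring B and gives 25 with no statistical step.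

Step 11. A light- and acid-sensitive octaene diiodide has to be borylated twice; protodeboronation and oligomerisation are the worries. The fallback sets out from 15 and 14 and comes back at 21. Miyaura borylation of 15 (B2pin2, PdCl2(PPh3)2, KOPh) gives the boryl alcohol F3, and MnO2 oxidation gives the boryl enal F4. The two-fold Wittig reaction of bis-ylide 17 (from 14 and NaOMe) with F4 runs through the mono-olefinated boryl ylide F5 (not isolated) straight to 21.

Further compounds
F1 | step 13 | triethylammonium salt of the (N-methoxycarbonyl)sulfamate of 22 | CC[NH+](CC)CC.COC(=O)[N-]S(=O)(=O)O[C@]1(C)C[C@@H](O[Si](C)(C)C(C)(C)C)CC(C)(C)\C1=C/C=C(C)/C=C/C=C(C)/C=C/C=C/C(C)=C/C=C/C(C)=C/B1OC(C)(C)C(C)(C)O1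
F2 | step 13 | ring A dienyl boronate: (3S,6E)-3-[(tert-butyldimethylsilyl)oxy] cyclohexene end carrying the all-E C20 chain ending in Bpin | CC1=C[C@@H](O[Si](C)(C)C(C)(C)C)CC(C)(C)\C1=C/C=C(C)/C=C/C=C(C)/C=C/C=C/C(C)=C/C=C/C(C)=C/B1OC(C)(C)C(C)(C)O1
F3 | step 11 | (2E)-2-methyl-3-(4,4,5,5-tetramethyl-1,3,2-dioxaborolan-2-yl)prop-2-en-1-ol | CC1(C)OB(OC1(C)C)/C=C(C)/CO
F4 | step 11 | (2E)-2-methyl-3-(4,4,5,5-tetramethyl-1,3,2-dioxaborolan-2-yl)prop-2-enal | CC1(C)OB(OC1(C)C)/C=C(C)/C=O
F5 | step 11 | mono-olefinated boryl ylide, all-E | c1ccccc1[P+](c1ccccc1)(c1ccccc1)[CH-]/C=C(C)/C=C/C=C/C(C)=C/C=C/C(C)=C/B1OC(C)(C)C(C)(C)O1
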